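## Structural features

The target is a cembrane-type diterpenoid: a fourteen-membered carbocycle (C1–C14) bridged by a seven-membered α-methylene lactone that runs from C1 through C15 (exocyclic methylene C16) and the carbonyl C17 to the oxygen on C12. The large ring carries an (E)-trisubstituted olefin at C4=C5 and a (Z)-trisubstituted olefin at C7=C8, separated by the doubly allylic C6 methylene, and methyl groups on C4, C8 and C12. There are four stereocentres: C1 (S) and the allylic carbinol C3 (S) in a 1,3-relation, and the adjacent pair C11 (R, secondary acetate) and C12 (S, fully substituted, bearing the lactone oxygen), which are erythro to each other. Fragile elements are the exo-methylene lactone (a Michael acceptor that base can open or isomerise, and that a free C3 hydroxyl could capture as a six-membered lactone), the secondary acetate next to a tertiary ester (acyl migration), the allylic alcohol and the skipped diene. The real difficulty is threefold: closing a fourteen-membered ring, setting C11/C12 in the right sense relative to the remote C1/C3 pair, and esterifying the hindered tertiary C12 oxygen. The key step exploits the vicinal oxygenation at C11 and C12 inside the large ring: both carbons can be carbonyl carbons of an open chain, and joining them reductively closes the ring at the diol. The same analysis shows that C3–C2–C1(–C15/C16/C17)–C14–C13–C12(–CH3) is the carbon pattern of ring-opened (S)-limonene, so C1 can be bought.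

## Logic of the disconnections

28 from 27. The bond cut is O–Si at C3. A free C3 hydroxyl cannot coexist with an activated C17 acyl group, because it would close a six-membered lactone, so it is released last. Nothing is gained in skeleton, but every later operation is spared a competing nucleophile. The forward step must remove silicon without base, so that the methylene lactone and the acetate survive.

27 from 25 (through 26). The bond cut is C17–O to the C12 oxygen. This opens the bicycle to a monocyclic hydroxy acid in which all four stereocentres are already present. The forward step must acylate a tertiary alcohol with retention. It is made unambiguous by having no other free hydroxyl in 25.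

25 from 22 (through 24 and 23). The two C17–O bonds of the acid are traced back to one silyl ether. An acrylate or enal would trap ketyl radicals and could not be present in the reductive ring closure, so C17 is carried at the alcohol level. The forward steps must free the primary oxygen in the presence of the secondary silyl ether at C3 and oxidise only that allylic alcohol.

22 from 21. The bond cut is acetyl C–O at O11. Acetylating straight after ring closure differentiates the two new hydroxyls at once and installs a group that is in the target. The forward step must distinguish a secondary from a tertiary alcohol.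

21 from 20. The bond cut is C11–C12. This removes the ring and two stereocentres and leaves an open chain with an aldehyde at C11 and a methyl ketone at C12. The forward step must close fourteen atoms end to end, must not touch two allylic C–O bonds and three olefins, and must give the (11R,12S) diol. The configurations (1S,3S) of 20 and (1S,3S,11R,12S) of 21 were checked centre by centre against 28 and map onto it without change. The design of 20 is altered only in its protecting groups, and both allylic oxygens are TBS ethers. A triethylsilyl ether on the primary C17 oxygen would not survive the acid that unmasks C11 and is marginal toward titanium and zinc chlorides. The two TBS ethers are told apart later by rate (primary against hindered secondary).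

20 from 18 (through 19). The bonds changed are the acetal C–O bonds at C11 and O–Si at C3. The aldehyde stays masked through the organometallic fragment union and is released one step before use. The forward hydrolysis must be mild enough for two TBS ethers.

18 from 7 and 15 (through 17 and 16). The bond cut is C3–C4. This is the allylic alcohol retron. It splits the chain into two halves of similar size and lets the (E)-C4=C5 olefin arise from syn hydrometalation of a methyl-capped alkyne. The forward step needs regiocontrol in the hydrometalation, selectivity for the aldehyde over the methyl ketone, and facial control at C3.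

7 from 1 (through 6, 5, 4, 3 and 2). The C3 and C12 carbonyl carbons are rejoined as the ring double bond of 1, and the C17–O bond is removed. This reaches a chiral-pool terpene that supplies C1 in the right configuration together with both carbonyl carbons. The forward steps must oxidise the isopropenyl methyl group selectively and cleave the ring olefin in the presence of the exocyclic one.

15 from 13 and 14, and 13 from 8 (through 12, 11, 10 and 9). The bonds cut are C5–C6, then C–Cl back to C–O, then the C11 acetal back to the distal olefin of 8. The (Z)-C7=C8 olefin is bought ready-made. The forward steps must cleave one of two trisubstituted olefins and substitute an allylic chloride without loss of the Z geometry.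

## Other disconnections considered

Alternative 1: The cut is the C15–C1 bond of the lactone, made before any macrocycle exists. The forward key step is a Claisen-type [3,3] ring expansion. A ketene acetal unit C17=C15 held on the oxygens of C12 and C13 combines with an (E)-C14=C1 alkene on C13: heating forms C15–C1 while C13–O breaks, and the product is the seven-membered lactone A1 with a cis C13=C14 olefin.
- In its favour: the ester of the tertiary C12 oxygen is never made by acylation, since the O–C17 bond comes from an acetal. This is a clear advantage over the chosen plan. C11/C12 come from open-chain, reagent-controlled oxidation chemistry and C1 from a concerted suprafacial shift, so the plan is also better on stereochemical predictability.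
- Against it here: A1 lacks C16 and carries an extra C13=C14 double bond that must be hydrogenated without touching the C7=C8 olefin. It is still open with respect to the carbocycle, so macrocyclisation, α-methylenation of the lactone and several protecting-group changes remain. The chiral pool no longer supplies C1.
- Comparison: in structure it is lactone first and ring last, the reverse of the chosen order. In mechanism it is pericyclic and stereospecific, against a radical coupling on a metal template. In step economy the chosen plan should be shorter, because 1 delivers ten skeletal carbons with C1 and both later carbonyl carbons in three steps.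

Alternative 2: The cut is the O–C12 bond of the lactone in an already closed fourteen-membered ring. In the forward key step BF3·OEt2 activates an (11R,12R)-epoxide. The carbonyl oxygen of a C17 tert-butyl acrylate attacks C12 from the rear (7-exo, inversion), the tert-butyl group leaves as 2-methylpropene A3, and the hydroxy lactone A2 results.
- In its favour: the tertiary C–O bond is formed at an electrophilic tertiary carbon, where substitution is electronically favoured, instead of forcing a hindered alcohol to act as nucleophile. On the lactone this is better than the chosen plan. C11 and C12 are fixed together by one stereodefined epoxide, which is also better than the pinacol. The end game after A2 is only acetylation and desilylation, which is shorter.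
- Against it here: the cut does not close the carbocycle, so a separate macrocyclisation that tolerates a trisubstituted epoxide and an acrylate is needed. The epoxide must be placed site- and face-selectively among three trisubstituted olefins. Under a Lewis acid it can also be opened across the ring by the C7=C8 olefin or rearrange.
- Comparison: in structure the two plans converge, since A2 is the desacetyl counterpart of 27. In mechanism it is a stereospecific substitution against a stereo-uncertain radical coupling. In step economy it is about equal overall, because what is saved after A2 is spent on ring and epoxide construction, whereas the chosen plan uses the two oxygens themselves to close the ring. The epoxide tactic is kept as the reserve for step 16.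

Alternative 3: The cut is C4–C5, as a triple bond. The forward key step is ring-closing alkyne metathesis between methyl-capped alkyne termini at C4 and C5 with Mo(≡C–C6H4-4-OMe)(OSiPh3)3. It gives the cycloalkyne A4 with loss of but-2-yne A5. The alkyne is then turned into the (E)-methyl-substituted olefin by hydroxyl-directed trans-hydrostannation and exchange of tin for methyl.
- In its favour: ring closure creates no stereocentre and takes place far from all four, which are set beforehand in open-chain intermediates. This is better than the chosen plan on stereochemical security. The catalyst tolerates esters, acetates, silyl ethers and olefins, so lactone and acetate can be in place. The E geometry is obtained deliberately, which is equal to the hydrozirconation used here.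
- Against it here: the lactone with its tertiary ester must first be built on an open chain, so the hardest bond is moved, not avoided. The sequence after metathesis (freeing the C3 hydroxyl, ruthenium-catalysed hydrostannation next to a methylene lactone, methylation) adds steps and tin reagents. Two alkyne-bearing fragments cost more steps than one allylic chloride coupling.
- Comparison: in structure the ring is closed on the flexible skipped-diene side and not at the stereogenic diol. In mechanism it is a catalytic metathesis driven by loss of A5, against a stoichiometric single-electron reduction. In step economy the chosen plan is shorter on paper, but the alternative is the better choice if reliability of ring closure is ranked above brevity.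

Key step: step 11

Assumption: neryl acetate (the commercial acetate of nerol) and prop-1-yn-1-ylmagnesium bromide (the commercial Grignard solution of propyne) are taken as purchasable, and ring locants of 21–28 follow the target numbering C1–C17 defined above.

## Route

Step 1
Reactants: 1 (S)-limonene
Product: 4 2-[(1S)-4-methylcyclohex-3-en-1-yl]prop-2-en-1-ol, via allyllithium 2 (not isolated), via allylboronate 3 (not isolated)
Conditions: n-BuLi, TMEDA, hexane, 25 °C; B(OMe)3, Et2O, −78 → 25 °C; H2O2, aq NaOH, 0 °C
Reagents that add atoms: hydrogen peroxide, OO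
Why: n-BuLi·TMEDA deprotonates the isopropenyl methyl group, the kinetically preferred allylic site, to a 2-substituted allyllithium with equivalent termini, so borylation and oxidative C–B cleavage can only give 4 (allylic metalation, then borylation–oxidation). The ring methine is not deprotonated, so the S centre is untouched.

Step 2
Reactants: 4 2-[(1S)-4-methylcyclohex-3-en-1-yl]prop-2-en-1-ol
Product: 5 tert-butyl(dimethyl){2-[(1S)-4-methylcyclohex-3-en-1-yl]prop-2-en-1-yloxy}silane
Conditions: TBSCl, imidazole, DMF, 25 °C
Reagents that add atoms: tert-butyl(chloro)dimethylsilane, CC(C)(C)[Si](C)(C)Cl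
Why: Imidazole-promoted silylation of an unhindered primary allylic alcohol. TBS is chosen because it must survive the acidic unmasking of C11 and the Lewis-acidic titanium and zinc chlorides of the ring closure.

Step 3
Reactants: 5 tert-butyl(dimethyl){2-[(1S)-4-methylcyclohex-3-en-1-yl]prop-2-en-1-yloxy}silane
Product: 7 (3S)-3-{3-[tert-butyl(dimethyl)silyloxy]prop-1-en-2-yl}-6-oxoheptanal, via ozonide 6 (not isolated)
Conditions: O3, CH2Cl2, −78 °C (Sudan Red 7B as end-point dye); PPh3, −78 → 25 °C
Reagents that add atoms: ozone, [O-][O+]=O
Why: Electrophilic ozone attacks the trisubstituted ring olefin much faster than the 1,1-disubstituted olefin, which the allylic silyloxy group deactivates further, and PPh3 reduces ozonide 6 (chemoselective ozonolysis). The stereocentre is β to the aldehyde and cannot epimerise by enolisation.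

Step 4
Reactants: 8 neryl acetate
Product: 10 (2Z)-3-methyl-6-oxohex-2-en-1-yl acetate, via ozonide 9 (not isolated)
Conditions: O3 (slight deficit, metered), CH2Cl2, −78 °C; PPh3, −78 → 25 °C
Reagents that add atoms: ozone, [O-][O+]=O
Why: The allylic acetate withdraws electron density from the proximal olefin, so the distal trisubstituted olefin is the more nucleophilic and is cleaved first when ozone is limiting (site-selective ozonolysis). The Z olefin is not involved.

Step 5
Reactants: 10 (2Z)-3-methyl-6-oxohex-2-en-1-yl acetate
Product: 12 (2Z)-6,6-dimethoxy-3-methylhex-2-en-1-ol, via acetal acetate 11 (not isolated)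
Conditions: HC(OMe)3, PPTS (cat.), MeOH, 25 °C; then K2CO3, 25 °C
Reagents that add atoms: trimethyl orthoformate, COC(OC)OC; methanol, CO
Why: Acid-catalysed acetalisation with the orthoformate as water scavenger, then base-catalysed methanolysis of the acetate in the same flask. Neither condition affects the Z olefin.

Step 6
Reactants: 12 (2Z)-6,6-dimethoxy-3-methylhex-2-en-1-ol
Product: 13 (2Z)-1-chloro-6,6-dimethoxy-3-methylhex-2-ene
Conditions: NCS, Me2S, CH2Cl2, −30 → 0 °C
Reagents that add atoms: N-chlorosuccinimide, O=C1CCC(=O)N1Cl
Why: Corey–Kim chlorination: chloride displaces the alkoxysulfonium group at the primary carbon by SN2, without allylic transposition or Z/E isomerisation, in a medium too weakly acidic to harm the acetal.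

Step 7
Reactants: 13 (2Z)-1-chloro-6,6-dimethoxy-3-methylhex-2-ene; 14 prop-1-yn-1-ylmagnesium bromide
Product: 15 (5Z)-9,9-dimethoxy-6-methylnon-5-en-2-yne
Conditions: CuCl (10 mol%), THF, 0 → 50 °C
Reagents that add atoms: none
Why: Copper-catalysed coupling of an alkynyl Grignard reagent with a primary allylic chloride. The alkynylcopper intermediate substitutes at the unhindered α-carbon, which keeps the Z geometry and gives the skipped enyne.

Step 8
Reactants: 15 (5Z)-9,9-dimethoxy-6-methylnon-5-en-2-yne; 7 (3S)-3-{3-[tert-butyl(dimethyl)silyloxy]prop-1-en-2-yl}-6-oxoheptanal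
Product: 18 (5S,7S,8E,11Z)-5-{3-[tert-butyl(dimethyl)silyloxy]prop-1-en-2-yl}-7-hydroxy-15,15-dimethoxy-8,12-dimethylpentadeca-8,11-dien-2-one, via alkenylzirconocene 16 (not isolated), via alkenylzinc 17 (not isolated)
Conditions: 15, Cp2Zr(H)Cl (slight excess), CH2Cl2, 25 °C; toluene, Me2Zn, −65 °C; 2-[1-(dimethylamino)ethyl]benzenethiol (single enantiomer, 10 mol%), 7, −30 → 0 °C; aq NH4Cl
Reagents that add atoms: none
Why: Cp2Zr(H)Cl adds syn across the alkyne and a slight excess equilibrates the regioisomers toward zirconium on the methyl-bearing carbon, which fixes the E geometry (C3 trans to C6). Transmetalation to zinc gives a reagent that adds to the aldehyde and not to the methyl ketone (Zr-to-Zn alkenyl transfer and aldehyde addition). C3 is set by the chiral amino thiol–zinc catalyst, whose enantiomer is chosen for attack on the Re face of the aldehyde (3S); the minor C3 epimer is a diastereomer and is removed by chromatography.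

Step 9
Reactants: 18 (5S,7S,8E,11Z)-5-{3-[tert-butyl(dimethyl)silyloxy]prop-1-en-2-yl}-7-hydroxy-15,15-dimethoxy-8,12-dimethylpentadeca-8,11-dien-2-one
Product: 19 (5S,7S,8E,11Z)-7-[tert-butyl(dimethyl)silyloxy]-5-{3-[tert-butyl(dimethyl)silyloxy]prop-1-en-2-yl}-15,15-dimethoxy-8,12-dimethylpentadeca-8,11-dien-2-one
Conditions: TBSCl, imidazole, DMAP (cat.), DMF, 25–35 °C
Reagents that add atoms: tert-butyl(chloro)dimethylsilane, CC(C)(C)[Si](C)(C)Cl
Why: Silylation of the secondary allylic alcohol with the chloride. A silyl triflate is avoided because it would ionise the dimethyl acetal and enolise the methyl ketone.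

Step 10
Reactants: 19 (5S,7S,8E,11Z)-7-[tert-butyl(dimethyl)silyloxy]-5-{3-[tert-butyl(dimethyl)silyloxy]prop-1-en-2-yl}-15,15-dimethoxy-8,12-dimethylpentadeca-8,11-dien-2-one
Product: 20 (4Z,7E,9S,11S)-9-[tert-butyl(dimethyl)silyloxy]-11-{3-[tert-butyl(dimethyl)silyloxy]prop-1-en-2-yl}-4,8-dimethyl-14-oxopentadeca-4,7-dienal
Conditions: PPTS (cat.), acetone/H2O (10:1), 40 °C
Reagents that add atoms: water, O
Why: Dimethyl acetals of aliphatic aldehydes hydrolyse under very mild acid, helped by transacetalisation to acetone, conditions under which primary and secondary TBS ethers should survive. The aldehyde is released only now, so it never meets an organometallic reagent.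

Step 11
Reactants: 20 (4Z,7E,9S,11S)-9-[tert-butyl(dimethyl)silyloxy]-11-{3-[tert-butyl(dimethyl)silyloxy]prop-1-en-2-yl}-4,8-dimethyl-14-oxopentadeca-4,7-dienal
Product: 21 (1S,3S,4E,7Z,11R,12S)-3-[tert-butyl(dimethyl)silyloxy]-1-{3-[tert-butyl(dimethyl)silyloxy]prop-1-en-2-yl}-4,8,12-trimethylcyclotetradeca-4,7-diene-11,12-diol
Conditions: TiCl3(DME)1.5, Zn–Cu couple, DME, reflux, then 25 °C; 20 added by syringe pump over about 30 h (high dilution), 25 °C; aq K2CO3
Reagents that add atoms: none
Why: Low-valent titanium made from TiCl3 and Zn–Cu transfers one electron first to the C11 aldehyde and then to the C12 ketone; the two titanium-bound ketyls, held on the same metal surface, join to the C11–C12 bond, and the titanium pinacolate is hydrolysed on work-up, deoxygenation to the olefin being suppressed at 25 °C. The closest known reaction type is the titanium-mediated intramolecular pinacol coupling of keto aldehydes to macrocyclic 1,2-diols. The ring closes end to end over fourteen atoms (formally 14-exo-trig at the carbonyl attacked); slow addition, the metal template and the two trisubstituted olefins, which remove rotors from the chain, favour it over oligomerisation. C11 and C12 are set together: their relative configuration follows from how the two titanium-bound oxygens and the ring chain sit in the coupling (oxygens gauche on titanium with C10 and C13 turned toward each other at a ring corner gives the erythro pair), and the face of C12 is chosen by the C1 centre two atoms away through the fold of the forming ring. The step needs the (11R,12S) isomer out of four; this is the weakest control of the route and is backed by correction at C11 and by recycling, as set out at the end. Chemoselectivity is secured by the substrate: both allylic oxygens are silyl ethers and not esters or free alcohols, C17 is at the alcohol level so no acrylate can trap a ketyl, and titanium ketyls, unlike samarium ones, are not expected to cyclise onto the unactivated C15=C16 olefin that stands in a 5-hexenyl relation to C12.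

Step 12
Reactants: 21 (1S,3S,4E,7Z,11R,12S)-3-[tert-butyl(dimethyl)silyloxy]-1-{3-[tert-butyl(dimethyl)silyloxy]prop-1-en-2-yl}-4,8,12-trimethylcyclotetradeca-4,7-diene-11,12-diol
Product: 22 (1S,3S,4E,7Z,11R,12S)-3-[tert-butyl(dimethyl)silyloxy]-1-{3-[tert-butyl(dimethyl)silyloxy]prop-1-en-2-yl}-12-hydroxy-4,8,12-trimethylcyclotetradeca-4,7-dien-11-yl acetate
Conditions: Ac2O, pyridine, DMAP (cat.), CH2Cl2, 0 → 25 °C
Reagents that add atoms: acetic anhydride, CC(=O)OC(C)=O
Why: DMAP-catalysed acetylation discriminates strongly between the secondary C11 hydroxyl and the tertiary C12 hydroxyl at low temperature with limited anhydride. After this step C12–OH is the only hydroxyl that C17 can later acylate.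

Step 13
Reactants: 22 (1S,3S,4E,7Z,11R,12S)-3-[tert-butyl(dimethyl)silyloxy]-1-{3-[tert-butyl(dimethyl)silyloxy]prop-1-en-2-yl}-12-hydroxy-4,8,12-trimethylcyclotetradeca-4,7-dien-11-yl acetate
Product: 23 (1S,3S,4E,7Z,11R,12S)-3-[tert-butyl(dimethyl)silyloxy]-12-hydroxy-1-(3-hydroxyprop-1-en-2-yl)-4,8,12-trimethylcyclotetradeca-4,7-dien-11-yl acetate
Conditions: HF·pyridine, pyridine, THF, 0 °C
Reagents that add atoms: none
Why: Buffered HF·pyridine cleaves the unhindered primary allylic TBS ether much faster than the secondary one at C3, which is shielded by the ring and the C4 methyl-bearing olefin (rate-selective desilylation). Acetate and tertiary alcohol are inert.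

Step 14
Reactants: 23 (1S,3S,4E,7Z,11R,12S)-3-[tert-butyl(dimethyl)silyloxy]-12-hydroxy-1-(3-hydroxyprop-1-en-2-yl)-4,8,12-trimethylcyclotetradeca-4,7-dien-11-yl acetate
Product: 24 (1S,3S,4E,7Z,11R,12S)-3-[tert-butyl(dimethyl)silyloxy]-12-hydroxy-4,8,12-trimethyl-1-(3-oxoprop-1-en-2-yl)cyclotetradeca-4,7-dien-11-yl acetate
Conditions: MnO2, CH2Cl2, 25 °C
Reagents that add atoms: none
Why: MnO2 oxidises allylic alcohols selectively. The only free allylic hydroxyl is the primary one; the tertiary alcohol and the silylated C3 carbinol cannot react.

Step 15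
Reactants: 24 (1S,3S,4E,7Z,11R,12S)-3-[tert-butyl(dimethyl)silyloxy]-12-hydroxy-4,8,12-trimethyl-1-(3-oxoprop-1-en-2-yl)cyclotetradeca-4,7-dien-11-yl acetate
Product: 25 2-[(1S,3S,4E,7Z,11R,12S)-11-acetoxy-3-[tert-butyl(dimethyl)silyloxy]-12-hydroxy-4,8,12-trimethylcyclotetradeca-4,7-dien-1-yl]prop-2-enoic acid
Conditions: NaClO2, NaH2PO4, 2-methyl-2-butene, t-BuOH/H2O, 0 → 25 °C
Reagents that add atoms: sodium chlorite, [Na+].[O-]Cl=O
Why: Pinnick oxidation converts the enal into the acid without touching the olefins, because 2-methyl-2-butene scavenges hypochlorous acid. The phosphate buffer spares the TBS ether and the acetate.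

Step 16
Reactants: 25 2-[(1S,3S,4E,7Z,11R,12S)-11-acetoxy-3-[tert-butyl(dimethyl)silyloxy]-12-hydroxy-4,8,12-trimethylcyclotetradeca-4,7-dien-1-yl]prop-2-enoic acid
Product: 27 (1S,3S,4E,7Z,11R,12S)-11-acetoxy-3-[tert-butyl(dimethyl)silyloxy]cembra-4,7,15(16)-trien-17,12-olide, via mixed anhydride 26 (not isolated)
Conditions: 2,4,6-Cl3C6H2COCl, Et3N, THF, 25 °C; then slow addition to DMAP, toluene, 80 °C (high dilution)
Reagents that add atoms: none
Why: Yamaguchi lactonisation: DMAP opens mixed anhydride 26 to an acylpyridinium ion that is captured by the only free hydroxyl, at C12, closing the seven-membered ring (7-exo-trig at the acyl carbon). The C12–O bond is not broken, so C12 keeps its configuration. DMAP-mediated acyl transfer is the standard way to acylate tertiary alcohols, and the ring formed is the one of the natural product.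

Step 17
Reactants: 27 (1S,3S,4E,7Z,11R,12S)-11-acetoxy-3-[tert-butyl(dimethyl)silyloxy]cembra-4,7,15(16)-trien-17,12-olide
Product: 28 (1S,3S,4E,7Z,11R,12S)-11-acetoxy-3-hydroxycembra-4,7,15(16)-trien-17,12-olide (CNP0130972.9)
Conditions: HF·pyridine, THF, 0 → 25 °C
Reagents that add atoms: none
Why: HF·pyridine removes the secondary TBS ether under weakly acidic, non-nucleophilic conditions. Basic fluoride is avoided because a C3 alkoxide could open the lactone to the six-membered isomer or add to the methylene lactone.

## Compound list

1 | (S)-limonene, (4S)-1-methyl-4-(prop-1-en-2-yl)cyclohex-1-ene | CC1=CC[C@H](CC1)C(C)=C | starting material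
2 | {2-[(1S)-4-methylcyclohex-3-en-1-yl]prop-2-en-1-yl}lithium | [Li]CC(=C)[C@@H]1CC=C(C)CC1 | intermediate
3 | dimethyl {2-[(1S)-4-methylcyclohex-3-en-1-yl]prop-2-en-1-yl}boronate | COB(OC)CC(=C)[C@@H]1CC=C(C)CC1 | intermediate
4 | 2-[(1S)-4-methylcyclohex-3-en-1-yl]prop-2-en-1-ol | OCC(=C)[C@@H]1CC=C(C)CC1 | intermediate
5 | tert-butyl(dimethyl){2-[(1S)-4-methylcyclohex-3-en-1-yl]prop-2-en-1-yloxy}silane | CC(C)(C)[Si](C)(C)OCC(=C)[C@@H]1CC=C(C)CC1 | intermediate
6 | secondary ozonide of the ring olefin of 5: (4S)-1-methyl-4-{3-[tert-butyl(dimethyl)silyloxy]prop-1-en-2-yl}-7,8,9-trioxabicyclo[4.2.1]nonane, mixture at the two trioxolane carbons | CC12CC[C@@H](CC(OO1)O2)C(=C)CO[Si](C)(C)C(C)(C)C | intermediate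
7 | (3S)-3-{3-[tert-butyl(dimethyl)silyloxy]prop-1-en-2-yl}-6-oxoheptanal | CC(=O)CC[C@@H](CC=O)C(=C)CO[Si](C)(C)C(C)(C)C | intermediate
8 | neryl acetate, (2Z)-3,7-dimethylocta-2,6-dien-1-yl acetate | CC(C)=CCC/C(C)=C\COC(C)=O | starting material
9 | secondary ozonide of the distal olefin of 8: (2Z)-5-(5,5-dimethyl-1,2,4-trioxolan-3-yl)-3-methylpent-2-en-1-yl acetate, racemic at the trioxolane carbon | CC1(C)OOC(CC/C(C)=C\COC(C)=O)O1 | intermediate
10 | (2Z)-3-methyl-6-oxohex-2-en-1-yl acetate | O=CCC/C(C)=C\COC(C)=O | intermediate
11 | (2Z)-6,6-dimethoxy-3-methylhex-2-en-1-yl acetate | COC(OC)CC/C(C)=C\COC(C)=O | intermediate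
12 | (2Z)-6,6-dimethoxy-3-methylhex-2-en-1-ol | COC(OC)CC/C(C)=C\CO | intermediate
13 | (2Z)-1-chloro-6,6-dimethoxy-3-methylhex-2-ene | COC(OC)CC/C(C)=C\CCl | intermediate
14 | prop-1-yn-1-ylmagnesium bromide | CC#C[Mg]Br | starting material
15 | (5Z)-9,9-dimethoxy-6-methylnon-5-en-2-yne | CC#CC/C=C(/C)CCC(OC)OC | intermediate
16 | chlorobis(cyclopentadienyl)[(2E,5Z)-9,9-dimethoxy-6-methylnona-2,5-dien-2-yl]zirconium | Cl[Zr](C1C=CC=C1)(C1C=CC=C1)/C(C)=C/C/C=C(/C)CCC(OC)OC | intermediate
17 | methyl[(2E,5Z)-9,9-dimethoxy-6-methylnona-2,5-dien-2-yl]zinc | C[Zn]/C(C)=C/C/C=C(/C)CCC(OC)OC | intermediate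
18 | (5S,7S,8E,11Z)-5-{3-[tert-butyl(dimethyl)silyloxy]prop-1-en-2-yl}-7-hydroxy-15,15-dimethoxy-8,12-dimethylpentadeca-8,11-dien-2-one | CC(=O)CC[C@@H](C[C@H](O)/C(C)=C/C/C=C(/C)CCC(OC)OC)C(=C)CO[Si](C)(C)C(C)(C)C | intermediate
19 | (5S,7S,8E,11Z)-7-[tert-butyl(dimethyl)silyloxy]-5-{3-[tert-butyl(dimethyl)silyloxy]prop-1-en-2-yl}-15,15-dimethoxy-8,12-dimethylpentadeca-8,11-dien-2-one | CC(=O)CC[C@@H](C[C@H](O[Si](C)(C)C(C)(C)C)/C(C)=C/C/C=C(/C)CCC(OC)OC)C(=C)CO[Si](C)(C)C(C)(C)C | intermediate
20 | (4Z,7E,9S,11S)-9-[tert-butyl(dimethyl)silyloxy]-11-{3-[tert-butyl(dimethyl)silyloxy]prop-1-en-2-yl}-4,8-dimethyl-14-oxopentadeca-4,7-dienal | CC(=O)CC[C@@H](C[C@H](O[Si](C)(C)C(C)(C)C)/C(C)=C/C/C=C(/C)CCC=O)C(=C)CO[Si](C)(C)C(C)(C)C | intermediate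
21 | (1S,3S,4E,7Z,11R,12S)-3-[tert-butyl(dimethyl)silyloxy]-1-{3-[tert-butyl(dimethyl)silyloxy]prop-1-en-2-yl}-4,8,12-trimethylcyclotetradeca-4,7-diene-11,12-diol | C=C(CO[Si](C)(C)C(C)(C)C)[C@@H]1C[C@H](O[Si](C)(C)C(C)(C)C)/C(C)=C/C/C=C(/C)CC[C@@H](O)[C@@](C)(O)CC1 | intermediate
22 | (1S,3S,4E,7Z,11R,12S)-3-[tert-butyl(dimethyl)silyloxy]-1-{3-[tert-butyl(dimethyl)silyloxy]prop-1-en-2-yl}-12-hydroxy-4,8,12-trimethylcyclotetradeca-4,7-dien-11-yl acetate | C=C(CO[Si](C)(C)C(C)(C)C)[C@@H]1C[C@H](O[Si](C)(C)C(C)(C)C)/C(C)=C/C/C=C(/C)CC[C@@H](OC(C)=O)[C@@](C)(O)CC1 | intermediate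
23 | (1S,3S,4E,7Z,11R,12S)-3-[tert-butyl(dimethyl)silyloxy]-12-hydroxy-1-(3-hydroxyprop-1-en-2-yl)-4,8,12-trimethylcyclotetradeca-4,7-dien-11-yl acetate | C=C(CO)[C@@H]1C[C@H](O[Si](C)(C)C(C)(C)C)/C(C)=C/C/C=C(/C)CC[C@@H](OC(C)=O)[C@@](C)(O)CC1 | intermediate
24 | (1S,3S,4E,7Z,11R,12S)-3-[tert-butyl(dimethyl)silyloxy]-12-hydroxy-4,8,12-trimethyl-1-(3-oxoprop-1-en-2-yl)cyclotetradeca-4,7-dien-11-yl acetate | C=C(C=O)[C@@H]1C[C@H](O[Si](C)(C)C(C)(C)C)/C(C)=C/C/C=C(/C)CC[C@@H](OC(C)=O)[C@@](C)(O)CC1 | intermediate
25 | 2-[(1S,3S,4E,7Z,11R,12S)-11-acetoxy-3-[tert-butyl(dimethyl)silyloxy]-12-hydroxy-4,8,12-trimethylcyclotetradeca-4,7-dien-1-yl]prop-2-enoic acid | C=C(C(=O)O)[C@@H]1C[C@H](O[Si](C)(C)C(C)(C)C)/C(C)=C/C/C=C(/C)CC[C@@H](OC(C)=O)[C@@](C)(O)CC1 | intermediate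
26 | mixed anhydride of 25 with 2,4,6-trichlorobenzoic acid | C=C(C(=O)OC(=O)c1c(Cl)cc(Cl)cc1Cl)[C@@H]2C[C@H](O[Si](C)(C)C(C)(C)C)/C(C)=C/C/C=C(/C)CC[C@@H](OC(C)=O)[C@@](C)(O)CC2 | intermediate
27 | (1S,3S,4E,7Z,11R,12S)-11-acetoxy-3-[tert-butyl(dimethyl)silyloxy]cembra-4,7,15(16)-trien-17,12-olide | C=C1C(=O)O[C@@]2(C)CC[C@H]1C[C@H](O[Si](C)(C)C(C)(C)C)/C(C)=C/C/C=C(/C)CC[C@H]2OC(C)=O | intermediate
28 | (1S,3S,4E,7Z,11R,12S)-11-acetoxy-3-hydroxycembra-4,7,15(16)-trien-17,12-olide (CNP0130972.9) | C=C1C(=O)O[C@@]2(C)CC[C@H]1C[C@H](O)/C(C)=C/C/C=C(/C)CC[C@H]2OC(C)=O | target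

## Step count and least certain steps

Total step count: 17 (each numbered step ends with an isolated product). Longest linear sequence: 14 steps, from 8 to 28 (steps 4–17); the branch from 1 to 7 adds 3 steps.

**Step 11 (key step).** The most likely failure is insufficient facial discrimination in the ketyl coupling. Titanium templates in open systems tend toward the threo pair, and C1 is remote from C12, so the wrong C11 or C12 configuration may dominate. Intermolecular coupling is possible if the dilution is lost.
- Fallback: C11 is set after ring closure instead of during it. The fallback sets out from 20 and returns to 21.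
- The 12S material of wrong C11 configuration, the (11S,12S)-diol F1, is oxidised at the secondary carbinol (SO3·pyridine, DMSO, i-Pr2NEt) to the 12-hydroxy 11-ketone F2.
- F2 is reduced under chelation control (Zn(BH4)2, Et2O, −30 °C). Hydride enters the five-membered zinc chelate from the side of the C12 methyl group, which gives the erythro diol 21.
- Material that closes with the wrong C12 configuration is cleaved at the glycol with NaIO4 in THF/H2O, which regenerates 20 for another pass.

**Step 16.** The most likely failure is slow acylation of the hindered tertiary hydroxyl. That would let intermolecular esterification, acetyl migration from O11 to O12 followed by closure onto O11, or base-induced isomerisation of the methylene group take over.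
- Fallback: the O–C12 bond is formed instead of the C17–O bond, by opening an epoxide with inversion. Because C12 is inverted in that closure, the fallback needs the opposite C12 series. It sets out from 20 and returns to 27.
- The titanium coupling of 20 also gives the other erythro product, the (11S,12R)-diol F3. Threo 12R material can be converted into F3 by the oxidation–chelate reduction described for step 11.
- F3 is mesylated at the secondary hydroxyl (MsCl, Et3N, 0 °C) to the C11 mesylate F4.
- K2CO3 in MeOH closes F4 with inversion at C11 to the (11R,12R)-epoxide F5.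
- Buffered HF·pyridine frees the primary alcohol, giving the epoxy alcohol F6.
- MnO2 gives the epoxy enal F7, and NaClO2 (buffered, with 2-methyl-2-butene) gives the epoxy acid F8.
- A trace of camphorsulfonic acid in CH2Cl2 lets the carboxyl group open the epoxide at the tertiary carbon (7-exo, inversion at C12) to the hydroxy lactone F9, the same compound as A2.
- Ac2O/DMAP converts F9 into 27.

**Step 8.** Three processes may go wrong: incomplete regiocontrol in the hydrozirconation, weak facial control at C3 (an aliphatic aldehyde, with zirconocene by-products promoting an uncatalysed background addition), and aldol self-condensation of the keto aldehyde.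
- Fallback: the C3 mixture is accepted and the configuration is corrected by substitution instead of by catalyst control. The fallback sets out from 7 and 15 and returns to 18.
- The epimers are diastereomers and are separated.
- The (5S,7R)-epimer F10 is inverted by a Mitsunobu reaction (4-nitrobenzoic acid, PPh3, DIAD, THF) to the (5S,7S) 4-nitrobenzoate F11.
- Methanolysis of F11 (K2CO3, MeOH) gives 18.

**Step 4.** The most likely failure is poor discrimination between the two trisubstituted olefins by ozone, and over-oxidation once the distal olefin is consumed.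
- Fallback: the selection is moved to a peracid, which responds more strongly to the electronic difference. The fallback sets out from 8 and returns to 10.
- mCPBA (1 equiv, CH2Cl2, 0 °C) gives the distal epoxide F12.
- H5IO6 in THF/H2O cleaves F12 to 10.

## Further compounds

F1 | step 11 | (1S,3S,4E,7Z,11S,12S)-3-[tert-butyl(dimethyl)silyloxy]-1-{3-[tert-butyl(dimethyl)silyloxy]prop-1-en-2-yl}-4,8,12-trimethylcyclotetradeca-4,7-diene-11,12-diol | C=C(CO[Si](C)(C)C(C)(C)C)[C@@H]1C[C@H](O[Si](C)(C)C(C)(C)C)/C(C)=C/C/C=C(/C)CC[C@H](O)[C@@](C)(O)CC1
F2 | step 11 | (1S,3S,4E,7Z,12S)-3-[tert-butyl(dimethyl)silyloxy]-1-{3-[tert-butyl(dimethyl)silyloxy]prop-1-en-2-yl}-12-hydroxy-4,8,12-trimethylcyclotetradeca-4,7-dien-11-one | C=C(CO[Si](C)(C)C(C)(C)C)[C@@H]1C[C@H](O[Si](C)(C)C(C)(C)C)/C(C)=C/C/C=C(/C)CCC(=O)[C@@](C)(O)CC1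
F3 | step 16 | (1S,3S,4E,7Z,11S,12R)-3-[tert-butyl(dimethyl)silyloxy]-1-{3-[tert-butyl(dimethyl)silyloxy]prop-1-en-2-yl}-4,8,12-trimethylcyclotetradeca-4,7-diene-11,12-diol | C=C(CO[Si](C)(C)C(C)(C)C)[C@@H]1C[C@H](O[Si](C)(C)C(C)(C)C)/C(C)=C/C/C=C(/C)CC[C@H](O)[C@](C)(O)CC1
F4 | step 16 | (1S,3S,4E,7Z,11S,12R)-3-[tert-butyl(dimethyl)silyloxy]-1-{3-[tert-butyl(dimethyl)silyloxy]prop-1-en-2-yl}-12-hydroxy-4,8,12-trimethylcyclotetradeca-4,7-dien-11-yl methanesulfonate | C=C(CO[Si](C)(C)C(C)(C)C)[C@@H]1C[C@H](O[Si](C)(C)C(C)(C)C)/C(C)=C/C/C=C(/C)CC[C@H](OS(C)(=O)=O)[C@](C)(O)CC1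
F5 | step 16 | (11R,12R)-11,12-epoxide of the (1S,3S,4E,7Z)-3-[tert-butyl(dimethyl)silyloxy]-1-{3-[tert-butyl(dimethyl)silyloxy]prop-1-en-2-yl}-4,8,12-trimethylcyclotetradeca-4,7-diene ring | C=C(CO[Si](C)(C)C(C)(C)C)[C@@H]1C[C@H](O[Si](C)(C)C(C)(C)C)/C(C)=C/C/C=C(/C)CC[C@H]2O[C@]2(C)CC1
F6 | step 16 | 2-[(1S,3S,4E,7Z,11R,12R)-3-[tert-butyl(dimethyl)silyloxy]-11,12-epoxy-4,8,12-trimethylcyclotetradeca-4,7-dien-1-yl]prop-2-en-1-ol | C=C(CO)[C@@H]1C[C@H](O[Si](C)(C)C(C)(C)C)/C(C)=C/C/C=C(/C)CC[C@H]2O[C@]2(C)CC1
F7 | step 16 | 2-[(1S,3S,4E,7Z,11R,12R)-3-[tert-butyl(dimethyl)silyloxy]-11,12-epoxy-4,8,12-trimethylcyclotetradeca-4,7-dien-1-yl]prop-2-enal | C=C(C=O)[C@@H]1C[C@H](O[Si](C)(C)C(C)(C)C)/C(C)=C/C/C=C(/C)CC[C@H]2O[C@]2(C)CC1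
F8 | step 16 | 2-[(1S,3S,4E,7Z,11R,12R)-3-[tert-butyl(dimethyl)silyloxy]-11,12-epoxy-4,8,12-trimethylcyclotetradeca-4,7-dien-1-yl]prop-2-enoic acid | C=C(C(=O)O)[C@@H]1C[C@H](O[Si](C)(C)C(C)(C)C)/C(C)=C/C/C=C(/C)CC[C@H]2O[C@]2(C)CC1
F9 | step 16 | (1S,3S,4E,7Z,11R,12S)-3-[tert-butyl(dimethyl)silyloxy]-11-hydroxycembra-4,7,15(16)-trien-17,12-olide | C=C1C(=O)O[C@@]2(C)CC[C@H]1C[C@H](O[Si](C)(C)C(C)(C)C)/C(C)=C/C/C=C(/C)CC[C@H]2O
F10 | step 8 | (5S,7R,8E,11Z)-5-{3-[tert-butyl(dimethyl)silyloxy]prop-1-en-2-yl}-7-hydroxy-15,15-dimethoxy-8,12-dimethylpentadeca-8,11-dien-2-one | CC(=O)CC[C@@H](C[C@@H](O)/C(C)=C/C/C=C(/C)CCC(OC)OC)C(=C)CO[Si](C)(C)C(C)(C)C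
F11 | step 8 | (5S,7S,8E,11Z)-5-{3-[tert-butyl(dimethyl)silyloxy]prop-1-en-2-yl}-15,15-dimethoxy-8,12-dimethyl-2-oxopentadeca-8,11-dien-7-yl 4-nitrobenzoate | CC(=O)CC[C@@H](C[C@H](OC(=O)c1ccc(cc1)[N+](=O)[O-])/C(C)=C/C/C=C(/C)CCC(OC)OC)C(=C)CO[Si](C)(C)C(C)(C)C
F12 | step 4 | (2Z)-5-(3,3-dimethyloxiran-2-yl)-3-methylpent-2-en-1-yl acetate, racemic epoxide | CC1(C)OC1CC/C(C)=C\COC(C)=O
A1 | alternative 1 | (4S,5Z,7S)-7-{(1R,4Z)-1-[tert-butyl(dimethyl)silyloxy]-4-methyl-6-[tri(propan-2-yl)silyloxy]hex-4-en-1-yl}-4-[2-(4-methoxybenzyloxy)ethyl]-7-methyl-4,7-dihydrooxepin-2(3H)-one | O=C1C[C@H](CCOCc2ccc(OC)cc2)/C=C\[C@](C)(O1)[C@@H](CC/C(C)=C\CO[Si](C(C)C)(C(C)C)C(C)C)O[Si](C)(C)C(C)(C)C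
A2 | alternative 2 | (1S,3S,4E,7Z,11R,12S)-3-[tert-butyl(dimethyl)silyloxy]-11-hydroxycembra-4,7,15(16)-trien-17,12-olide | C=C1C(=O)O[C@@]2(C)CC[C@H]1C[C@H](O[Si](C)(C)C(C)(C)C)/C(C)=C/C/C=C(/C)CC[C@H]2O
A3 | alternative 2 | 2-methylpropene | CC(C)=C
A4 | alternative 3 | (1S,3S,7Z,11R,12S)-11-acetoxy-3-(triethylsilyloxy)-4-norcembra-7,15(16)-dien-4-yn-17,12-olide (fourteen-membered 4,5-cycloalkyne, no methyl on C4) | C=C1C(=O)O[C@@]2(C)CC[C@H]1C[C@H](O[Si](CC)(CC)CC)C#CC/C=C(/C)CC[C@H]2OC(C)=O
A5 | alternative 3 | but-2-yne | CC#CC
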